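**Retrosynthetic overview**
1. The target is epicatechin‑(6'→8)‑catechin, reached by global hydrogenolysis of nona‑O‑benzyl dimer 10. Rings A, B and C of both units and all four stereocentres come intact from (+)‑catechin and (−)‑epicatechin.
2. The C6'–C8 biaryl bond comes from a Hiyama–Denmark coupling of cyclic silyl ether 8 (epicatechin half) with 8‑bromide 4 (catechin half).
3. Compound 8 comes from a new 3‑O‑hydrosilyl‑directed, iridium‑catalysed C6'–H silylation of tetra‑O‑benzylepicatechin 6. The oxasiline made here is the only ring formed in the route, and it is opened again in the coupling.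
4. Compound 4 comes from catechin by benzylation and C8‑selective bromination.

Assumption: the SMILES defines four stereocentres and no axial descriptor, so the C6'–C8 biaryl axis is treated as configurationally unspecified; both natural flavan‑3‑ols are bought as single enantiomers.

**Step 1**
Reactants: 1 (+)-catechin
Product: 2 5,7,3',4'-tetra-O-benzyl-(+)-catechin (2R,3S; free 3-OH)
Conditions: BnBr (4.4 equiv), K2CO3 (5 equiv), DMF, 0 °C to rt, Ar
Reagents that add atoms: benzyl bromide, BrCc1ccccc1
Why: Williamson ether synthesis in which K2CO3 deprotonates only the four phenols, so the secondary 3-OH stays free and no stereocentre is touched.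

**Step 2**
Reactants: 2 5,7,3',4'-tetra-O-benzyl-(+)-catechin
Product: 3 3,5,7,3',4'-penta-O-benzyl-(+)-catechin (2R,3S)
Conditions: NaH (1.5 equiv), BnBr (1.3 equiv), n-Bu4NI (cat.), DMF, 0 °C to rt
Reagents that add atoms: benzyl bromide, BrCc1ccccc1
Why: Williamson etherification of the secondary alkoxide; with every phenol capped there is no quinone-methide pathway for C2 epimerisation.

**Step 3**
Reactants: 3 3,5,7,3',4'-penta-O-benzyl-(+)-catechin
Product: 4 8-bromo-3,5,7,3',4'-penta-O-benzyl-(+)-catechin (2R,3S)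
Conditions: NBS (1.05 equiv), CH2Cl2, −78 °C to rt
Reagents that add atoms: N-bromosuccinimide, O=C1CCC(=O)N1Br
Why: Electrophilic aromatic bromination, which with one equivalent of NBS goes selectively to C8, the most nucleophilic position of the phloroglucinol-type ring A in benzylated flavan-3-ols.

**Step 4**
Reactants: 5 (−)-epicatechin
Product: 6 5,7,3',4'-tetra-O-benzyl-(−)-epicatechin (2R,3R; free 3-OH)
Conditions: BnBr (4.4 equiv), K2CO3 (5 equiv), DMF, 0 °C to rt, Ar
Reagents that add atoms: benzyl bromide, BrCc1ccccc1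
Why: Phenol-selective Williamson ether synthesis under mild carbonate conditions at room temperature, which leave the 2,3-cis stereocentres and the 3-OH untouched.

**Step 5**
Reactants: 6 5,7,3',4'-tetra-O-benzyl-(−)-epicatechin
Product: 8 cyclic silyl ether of 6 in which SiEt2 bridges O3 to C6' (six-membered oxasiline cis-fused to ring C; 2R,3R), via hydrosilyl ether 7 (not isolated)
Conditions: Et2SiH2 (1.5 equiv), [Ir(cod)OMe]2 (0.5 mol %), THF, rt; evaporate; [Ir(cod)OMe]2 (2 mol %), 3,4,7,8-tetramethyl-1,10-phenanthroline (5 mol %), norbornene (1.2 equiv), THF, 100 °C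
Reagents that add atoms: diethylsilane, CC[SiH2]CC
Why: Proposed new method: the 3-O-(hydrido)silyl ether 7 directs iridium-catalysed dehydrogenative C–H silylation to the remote ring B carbon C6' — Si–H oxidative addition to the iridium–tetramethylphenanthroline centre and hydrogen transfer to norbornene give an iridium silyl species, the tether (O3–C3–C2–C1' held gauche in the 2,3-cis half-chair) brings only C2'–H and C6'–H within reach, cleavage occurs at C6' because C2' is flanked by the 3'-benzyloxy group, and C–Si reductive elimination closes the six-membered oxasiline; the closest known reaction type is the iridium-catalysed hydroxyl-directed ortho C–H silylation of hydrosilyl ethers of benzylic alcohols to five-membered benzoxasiloles, here extended by one ring atom to a homobenzylic alcohol on a flavan-3-ol, and the same O3-to-C6' six-membered closure is known for carbon electrophiles (oxa-Pictet–Spengler), which supports the geometry; this step alone selects C6' as the biaryl junction and no stereocentre is formed or disturbed.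

**Step 6**
Reactants: 8 cyclic silyl ether (O3–SiEt2–C6' bridged tetra-O-benzylepicatechin); 4 8-bromo-penta-O-benzyl-(+)-catechin
Product: 10 5,7,3',4'-tetra-O-benzyl-(−)-epicatechin-(6'→8)-3,5,7,3',4'-penta-O-benzyl-(+)-catechin (nona-O-benzyl dimer; free 3-OH on the epicatechin unit), via sodium silanolate 9 (not isolated)
Conditions: NaOH (3 M aq, 3 equiv), THF, rt; then 4, Pd(P(t-Bu)3)2 (5 mol %), THF/toluene, 80 °C
Reagents that add atoms: none
Why: Hiyama–Denmark cross-coupling in which hydroxide opens the Si–O bond to aryl silanolate 9, which transmetalates through a Si–O–Pd linkage to the arylpalladium bromide formed from 4 and zerovalent palladium, the bulky trialkylphosphine supporting oxidative addition and reductive elimination to the tri-ortho-substituted biaryl without touching any stereocentre.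

**Step 7**
Reactants: 10 nona-O-benzyl dimer
Product: 11 CNP0353739.2, (−)-epicatechin-(6'→8)-(+)-catechin
Conditions: H2 (1 atm), Pd(OH)2/C (20 wt %), THF/MeOH/H2O, rt; Sephadex LH-20, lyophilise under Ar
Reagents that add atoms: none
Why: Heterogeneous hydrogenolysis of all nine benzyl ethers under neutral conditions, as established for benzylated flavan-3-ol oligomers, leaves the cyclic C2–O1 ethers and the four stereocentres intact.

**Compound list**
1 | (+)-catechin, (2R,3S)-2-(3,4-dihydroxyphenyl)chromane-3,5,7-triol | Oc1cc(O)c2c(c1)O[C@H](c1ccc(O)c(O)c1)[C@@H](O)C2 | starting material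
2 | 5,7,3',4'-tetra-O-benzyl-(+)-catechin | c1ccccc1COc1cc(OCc2ccccc2)c2c(c1)O[C@H](c1ccc(OCc3ccccc3)c(OCc3ccccc3)c1)[C@@H](O)C2 | intermediate
3 | 3,5,7,3',4'-penta-O-benzyl-(+)-catechin | c1ccccc1COc1cc(OCc2ccccc2)c2c(c1)O[C@H](c1ccc(OCc3ccccc3)c(OCc3ccccc3)c1)[C@@H](OCc1ccccc1)C2 | intermediate
4 | 8-bromo-3,5,7,3',4'-penta-O-benzyl-(+)-catechin | c1ccccc1COc1cc(OCc2ccccc2)c2c(c1Br)O[C@H](c1ccc(OCc3ccccc3)c(OCc3ccccc3)c1)[C@@H](OCc1ccccc1)C2 | intermediate
5 | (−)-epicatechin, (2R,3R)-2-(3,4-dihydroxyphenyl)chromane-3,5,7-triol | Oc1cc(O)c2c(c1)O[C@H](c1ccc(O)c(O)c1)[C@H](O)C2 | starting material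
6 | 5,7,3',4'-tetra-O-benzyl-(−)-epicatechin | c1ccccc1COc1cc(OCc2ccccc2)c2c(c1)O[C@H](c1ccc(OCc3ccccc3)c(OCc3ccccc3)c1)[C@H](O)C2 | intermediate
7 | 3-O-(diethylsilyl)-5,7,3',4'-tetra-O-benzyl-(−)-epicatechin (Si–H ether, not isolated) | c1ccccc1COc1cc(OCc2ccccc2)c2c(c1)O[C@H](c1ccc(OCc3ccccc3)c(OCc3ccccc3)c1)[C@H](O[SiH](CC)CC)C2 | intermediate
8 | O3,C6'-(diethylsilylene)-bridged 5,7,3',4'-tetra-O-benzyl-(−)-epicatechin (2R,3R; six-membered oxasiline) | c1ccccc1COc1cc(OCc2ccccc2)c2c(c1)O[C@@H]1c3cc(OCc4ccccc4)c(OCc4ccccc4)cc3[Si](CC)(CC)O[C@@H]1C2 | intermediate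
9 | sodium silanolate of 6'-[diethyl(hydroxy)silyl]-5,7,3',4'-tetra-O-benzyl-(−)-epicatechin (not isolated) | c1ccccc1COc1cc(OCc2ccccc2)c2c(c1)O[C@H](c1cc(OCc3ccccc3)c(OCc3ccccc3)cc1[Si](CC)(CC)[O-])[C@H](O)C2.[Na+] | intermediate
10 | 5,7,3',4'-tetra-O-benzyl-(−)-epicatechin-(6'→8)-3,5,7,3',4'-penta-O-benzyl-(+)-catechin | c1ccccc1COc1cc(OCc2ccccc2)c2c(c1)O[C@H](c1cc(OCc3ccccc3)c(OCc3ccccc3)cc1-c1c(OCc3ccccc3)cc(OCc3ccccc3)c3c1O[C@H](c1ccc(OCc4ccccc4)c(OCc4ccccc4)c1)[C@@H](OCc1ccccc1)C3)[C@H](O)C2 | intermediate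
11 | CNP0353739.2, (−)-epicatechin-(6'→8)-(+)-catechin | Oc1cc(O)c2c(c1)O[C@H](c1cc(O)c(O)cc1-c1c(O)cc(O)c3c1O[C@H](c1ccc(O)c(O)c1)[C@@H](O)C3)[C@H](O)C2 | target

**Step count and risk**
Total steps: 7. Longest linear sequence: 5 steps (1 → 2 → 3 → 4 → 10 → 11); the epicatechin branch is 5 → 6 → 8 and joins at step 6.

The three steps most likely to fail:

Step 5 (the proposed new silylation). The six-membered closure may be slow compared with the five-membered benzoxasilole case, and intermolecular silylation or hydrosilylation of norbornene could compete. The fallback uses known chemistry, sets out from 6 and 4, and comes back to the route at 11. Compound 6 is treated with NBS (3.2 equiv, CH2Cl2/MeCN, 0 °C to rt). Bromination takes C8 and C6 of ring A first and then C6' of ring B (para to the 3'-oxygen, the usual site in 4-alkyl-1,2-dialkoxybenzenes), giving 6,8,6'-tribromo-5,7,3',4'-tetra-O-benzyl-(−)-epicatechin F1. Bromide 4 is converted by Br/Li exchange (n-BuLi, THF, −78 °C) and a quench with 2-isopropoxy-4,4,5,5-tetramethyl-1,3,2-dioxaborolane into 8-(pinacolboryl)-penta-O-benzyl-(+)-catechin F2. A site-selective Suzuki–Miyaura coupling (Pd(OAc)2, SPhos, K3PO4, toluene/H2O, 90 °C) should engage only the C6'–Br bond, which has a single ortho substituent; the two ring A bromides are each flanked by two oxygen substituents and add to palladium much more slowly. This gives 6,8-dibromo nona-O-benzyl dimer F3. Hydrogenolysis over Pd(OH)2/C with H2 and Et3N then removes the nine benzyl groups and both blocking bromides in one operation to give 11.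

Step 6 (Hiyama–Denmark coupling of two hindered, electron-rich partners). Slow transmetalation or protodesilylation could dominate. The fallback sets out from 8 and comes back at 10. Tamao–Fleming oxidation of 8 (H2O2, KHCO3, THF/MeOH) gives 6'-hydroxy-5,7,3',4'-tetra-O-benzyl-(−)-epicatechin F4. Selective phenol triflation (PhNTf2, K2CO3, DMF) gives 6'-trifluoromethanesulfonyloxy-5,7,3',4'-tetra-O-benzyl-(−)-epicatechin F5. Suzuki–Miyaura coupling of F5 with boronate F2 (made from 4 as described for step 5; Pd(OAc)2, SPhos, K3PO4, dioxane/H2O, 90 °C) delivers 10, which moves the nucleophilic role to the catechin half.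

Step 7 (ninefold debenzylation to an air-sensitive polyphenol). Incomplete cleavage or reductive opening of ring C is possible. The fallback sets out from 10 and comes back at 11 with no new intermediate. It replaces hydrogenolysis by Lewis-acid dealkylation with a cation scavenger (BCl3, pentamethylbenzene, CH2Cl2, −78 °C, quench with MeOH), which cleaves aryl benzyl ethers without a metal surface or hydrogen.

**Further compounds**
F1 | step 5 | 6,8,6'-tribromo-5,7,3',4'-tetra-O-benzyl-(−)-epicatechin | c1ccccc1COc1c(Br)c(OCc2ccccc2)c2c(c1Br)O[C@H](c1cc(OCc3ccccc3)c(OCc3ccccc3)cc1Br)[C@H](O)C2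
F2 | step 5 | 8-(4,4,5,5-tetramethyl-1,3,2-dioxaborolan-2-yl)-3,5,7,3',4'-penta-O-benzyl-(+)-catechin | c1ccccc1COc1cc(OCc2ccccc2)c2c(c1B3OC(C)(C)C(C)(C)O3)O[C@H](c1ccc(OCc3ccccc3)c(OCc3ccccc3)c1)[C@@H](OCc1ccccc1)C2
F3 | step 5 | 6,8-dibromo-5,7,3',4'-tetra-O-benzyl-(−)-epicatechin-(6'→8)-3,5,7,3',4'-penta-O-benzyl-(+)-catechin | c1ccccc1COc1c(Br)c(OCc2ccccc2)c2c(c1Br)O[C@H](c1cc(OCc3ccccc3)c(OCc3ccccc3)cc1-c1c(OCc3ccccc3)cc(OCc3ccccc3)c3c1O[C@H](c1ccc(OCc4ccccc4)c(OCc4ccccc4)c1)[C@@H](OCc1ccccc1)C3)[C@H](O)C2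
F4 | step 6 | 6'-hydroxy-5,7,3',4'-tetra-O-benzyl-(−)-epicatechin | c1ccccc1COc1cc(OCc2ccccc2)c2c(c1)O[C@H](c1cc(OCc3ccccc3)c(OCc3ccccc3)cc1O)[C@H](O)C2
F5 | step 6 | 6'-trifluoromethanesulfonyloxy-5,7,3',4'-tetra-O-benzyl-(−)-epicatechin | c1ccccc1COc1cc(OCc2ccccc2)c2c(c1)O[C@H](c1cc(OCc3ccccc3)c(OCc3ccccc3)cc1OS(=O)(=O)C(F)(F)F)[C@H](O)C2
F0 | step 7 | none | none
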